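**Plan**

- Retrosynthesis: both epoxides go back to the E,E-1(10),4-diene. The butenolide is cut at O6–C12 (ester) and C7=C11 (intramolecular Horner–Wadsworth–Emmons on a C7 ketone). The ten-membered ring is then cut at C1–C2.
- This cut is possible because C2–C3 is the only CH2–CH2 unit of the ring and C1 is the CH end of the C1=C10 alkene. C1 becomes an E-vinyl iodide and C2 the terminus of a C2=C3 vinyl group on a C2–C5 diene (sp2–sp3 closure).
- The open chain is cut at C5–C6 (dienyl–aldehyde addition) and C8–C9 (propargylation of glyceraldehyde). C14 arrives by methylalumination of the C10≡C1 alkyne.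
- Forward order: C6–C10/C1 chain, dienyl unit at C6, vinyl iodide, ten-membered carbocycle, 4,5-epoxide, butenolide, 1,10-epoxide.
- Stereochemistry: C7 of (R)-glyceraldehyde (later erased as the ketone) controls C8 and then C6 through two Felkin-type additions. C4/C5 follow from C6 by hydroxyl-directed epoxidation, and C1/C10 from peripheral peracid attack. Both E alkenes come from syn-carbometalation and retentive couplings.

Key step: step 12

Remark: all carbons carry germacrane numbers (C14 on C10, C15 on C4; α/β as in the usual germacranolide drawing, the target being 1R,4R,5R,6S,8S,10R); the phosphonate-bearing carbon C11 is carried as an inconsequential epimer mixture until it becomes sp2.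

**Route**

Step 1
Reactants: 1 (R)-2,2-dimethyl-1,3-dioxolane-4-carbaldehyde; 2 propargyl bromide
Product: 4 (S)-1-[(R)-2,2-dimethyl-1,3-dioxolan-4-yl]but-3-yn-1-ol, via allenylzinc bromide 3 (not isolated)
Conditions: Zn dust, THF–sat. aq NH4Cl, 0 °C → rt
Reagents that add atoms: none
Why: Barbier propargylation in which the allenylzinc adds by an SE2' transition state to the Felkin–Anh face of the α-alkoxy aldehyde, so the anti (erythro) homopropargylic alcohol should predominate and C8 (S) is set from the resident C7 centre; the minor syn isomer is removed by chromatography.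

Step 2
Reactants: 4 (S)-1-[(R)-2,2-dimethyl-1,3-dioxolan-4-yl]but-3-yn-1-ol
Product: 5 (S)-1-[(R)-2,2-dimethyl-1,3-dioxolan-4-yl]but-3-yn-1-yl 2-methylpropanoate
Conditions: i-PrCOCl, pyridine, DMAP (cat.), CH2Cl2, 0 °C → rt
Reagents that add atoms: isobutyryl chloride CC(C)C(=O)Cl
Why: DMAP-catalysed acylation installs the final C8 isobutyrate at once, so no protecting-group exchange at C8 is needed later.

Step 3
Reactants: 5 (S)-1-[(R)-2,2-dimethyl-1,3-dioxolan-4-yl]but-3-yn-1-yl 2-methylpropanoate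
Product: 6 (2R,3S)-1,2-dihydroxyhex-5-yn-3-yl 2-methylpropanoate
Conditions: AcOH–H2O (4:1), 40 °C
Reagents that add atoms: none
Why: Mild acid hydrolysis of a terminal isopropylidene acetal, under which the hindered ester should neither cleave nor migrate appreciably.

Step 4
Reactants: 6 (2R,3S)-1,2-dihydroxyhex-5-yn-3-yl 2-methylpropanoate
Product: 7 (2R,3S)-1,2-bis(triethylsilyloxy)hex-5-yn-3-yl 2-methylpropanoate
Conditions: Et3SiOTf, 2,6-lutidine, CH2Cl2, −78 °C
Reagents that add atoms: triethylsilyl trifluoromethanesulfonate CC[Si](CC)(CC)OS(=O)(=O)C(F)(F)F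
Why: Silyl triflate silylation of both hydroxyls is fast at low temperature and should outrun acyl migration from O8.

Step 5
Reactants: 7 (2R,3S)-1,2-bis(triethylsilyloxy)hex-5-yn-3-yl 2-methylpropanoate
Product: 9 (2S,3S)-1-oxo-2-(triethylsilyloxy)hex-5-yn-3-yl 2-methylpropanoate, via alkoxysulfonium chloride 8 (not isolated)
Conditions: (COCl)2, DMSO, CH2Cl2, −78 → −30 °C; i-Pr2NEt, −78 → −20 °C, cold buffered quench
Reagents that add atoms: none
Why: Swern oxidation applied directly to a bis-silyl ether, in which the chlorosulfonium salt cleaves only the unhindered primary Si–O bond and the resulting alkoxysulfonium collapses to the C6 aldehyde; the hindered base and cold quench limit C7 epimerisation and β-elimination of the C8 ester.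

Step 6
Reactants: 10 prop-2-yn-1-ol
Product: 12 (E)-3-iodo-2-methylprop-2-en-1-ol, via alkenylalane 11 (not isolated)
Conditions: AlMe3, Cp2ZrCl2 (25 mol%), CH2Cl2, 0 °C → rt; I2, THF, −30 → 0 °C
Reagents that add atoms: trimethylaluminium C[Al](C)C; iodine II
Why: Negishi zirconium-catalysed methylalumination adds methyl and aluminium syn across the alkyne with aluminium at the terminus, and iodinolysis with retention gives the E iodide.

Step 7
Reactants: 12 (E)-3-iodo-2-methylprop-2-en-1-ol
Product: 13 (E)-3-iodo-2-methylprop-2-enal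
Conditions: MnO2, CH2Cl2, rt
Reagents that add atoms: none
Why: Allylic alcohol oxidation with MnO2, which leaves the iodoalkene geometry untouched.

Step 8
Reactants: 13 (E)-3-iodo-2-methylprop-2-enal
Product: 14 (E)-1-iodo-2-methylbuta-1,3-diene
Conditions: Ph3PCH3Br, KN(SiMe3)2, THF, 0 °C; then 13, −78 → 0 °C
Reagents that add atoms: methyltriphenylphosphonium bromide C[P+](c1ccccc1)(c1ccccc1)c1ccccc1.[Br-]
Why: Wittig methylenation creates the C2=C3 vinyl group with no geometric issue; the volatile diene is used as a solution.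

Step 9
Reactants: 9 (2S,3S)-1-oxo-2-(triethylsilyloxy)hex-5-yn-3-yl 2-methylpropanoate; 14 (E)-1-iodo-2-methylbuta-1,3-diene
Product: 16 (3E,5R,6R,7S)-5-hydroxy-3-methyl-6-(triethylsilyloxy)deca-1,3-dien-9-yn-7-yl 2-methylpropanoate, via dienylchromium dichloride 15 (not isolated)
Conditions: CrCl2 (4 equiv), NiCl2 (2 mol%), DMF–THF, rt
Reagents that add atoms: none
Why: Nozaki–Hiyama–Kishi coupling, whose alkenyl trivalent-chromium species adds to the aldehyde only (ester and terminal alkyne are inert) with retention of the E geometry; Felkin–Anh attack anti to the α-silyloxy group, reinforced by the anti β-acyloxy group, should set C6 (R).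

Step 10
Reactants: 16 (3E,5R,6R,7S)-5-hydroxy-3-methyl-6-(triethylsilyloxy)deca-1,3-dien-9-yn-7-yl 2-methylpropanoate
Product: 17 (3E,5R,6S,7S)-5-(tert-butyldimethylsilyloxy)-3-methyl-6-(triethylsilyloxy)deca-1,3-dien-9-yn-7-yl 2-methylpropanoate
Conditions: t-BuMe2SiOTf, 2,6-lutidine, CH2Cl2, −78 → 0 °C
Reagents that add atoms: tert-butyldimethylsilyl trifluoromethanesulfonate CC(C)(C)[Si](C)(C)OS(=O)(=O)C(F)(F)F
Why: Silyl triflate silylation of the hindered dienylic alcohol under non-basic conditions (no silyl migration), giving a C6 ether more robust than the C7 triethylsilyl ether.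

Step 11
Reactants: 17 (3E,5R,6S,7S)-5-(tert-butyldimethylsilyloxy)-3-methyl-6-(triethylsilyloxy)deca-1,3-dien-9-yn-7-yl 2-methylpropanoate
Product: 19 (3E,5R,6S,7S,9E)-5-(tert-butyldimethylsilyloxy)-10-iodo-3,9-dimethyl-6-(triethylsilyloxy)deca-1,3,9-trien-7-yl 2-methylpropanoate, via alkenylalane 18 (not isolated)
Conditions: AlMe3, Cp2ZrCl2, H2O (1.5 equiv), CH2Cl2, −30 °C; I2, THF, −30 → 0 °C
Reagents that add atoms: trimethylaluminium C[Al](C)C; iodine II
Why: Water-accelerated Negishi carboalumination–iodinolysis delivers C14 and the E C1 iodide by syn addition across the terminal alkyne; at −30 °C the diene, silyl ethers and hindered ester are expected to survive.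

Step 12
Reactants: 19 (3E,5R,6S,7S,9E)-5-(tert-butyldimethylsilyloxy)-10-iodo-3,9-dimethyl-6-(triethylsilyloxy)deca-1,3,9-trien-7-yl 2-methylpropanoate
Product: 21 (1S,2S,3R,4E,8E)-3-(tert-butyldimethylsilyloxy)-5,9-dimethyl-2-(triethylsilyloxy)cyclodeca-4,8-dien-1-yl 2-methylpropanoate, via B-alkyl-9-BBN borane 20 (not isolated)
Conditions: 9-BBN, THF, 0 °C → rt; then slow addition to Pd(dppf)Cl2 (15 mol%), AsPh3, Cs2CO3, DMF–THF–H2O, 50 °C, 2 mM
Reagents that add atoms: none
Why: 9-BBN adds anti-Markovnikov to the monosubstituted C2=C3 terminus of the diene only (the trisubstituted alkenes and the iodoalkene are too hindered) to give the primary C2 borane; Pd(dppf)Cl2 (divalent palladium) is reduced in situ to zerovalent palladium, which inserts into the C1–I bond with retention, the base-activated borane transmetallates and reductive elimination forms C1–C2. The closest known reaction type is the B-alkyl Suzuki–Miyaura macrocyclisation of an in situ 9-BBN adduct onto a vinyl iodide. The one ring formed is the ten-membered carbocycle, closed end to end (sp3–sp2) through an eleven-membered palladacycle. No stereocentre is created, and both trisubstituted E alkenes enter with fixed geometry, so none is decided under ring strain. The step needs chemoselective hydroboration, ring closure over oligomerisation and no β-hydride elimination, which the bulk of 9-BBN, slow addition into dilute catalyst, the wide-bite-angle dppf ligand with AsPh3 and mild aqueous Cs2CO3 (ester and silyl ethers intact) should secure. From here on temperatures stay at or below 50 °C so that the E,E-cyclodeca-1,5-diene does not undergo Cope rearrangement.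

Step 13
Reactants: 21 (1S,2S,3R,4E,8E)-3-(tert-butyldimethylsilyloxy)-5,9-dimethyl-2-(triethylsilyloxy)cyclodeca-4,8-dien-1-yl 2-methylpropanoate
Product: 22 (1S,2S,3R,4E,8E)-3-(tert-butyldimethylsilyloxy)-2-hydroxy-5,9-dimethylcyclodeca-4,8-dien-1-yl 2-methylpropanoate
Conditions: PPTS (cat.), MeOH–CH2Cl2, 0 °C
Reagents that add atoms: none
Why: Acid-catalysed methanolysis removes the triethylsilyl ether far faster than the tert-butyldimethylsilyl ether, freeing only the C7 hydroxyl.

Step 14
Reactants: 22 (1S,2S,3R,4E,8E)-3-(tert-butyldimethylsilyloxy)-2-hydroxy-5,9-dimethylcyclodeca-4,8-dien-1-yl 2-methylpropanoate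
Product: 23 (1S,3R,4E,8E)-3-(tert-butyldimethylsilyloxy)-5,9-dimethyl-2-oxocyclodeca-4,8-dien-1-yl 2-methylpropanoate
Conditions: Dess–Martin periodinane, CH2Cl2, 0 °C → rt
Reagents that add atoms: none
Why: Dess–Martin oxidation gives the C7 ketone under near-neutral conditions that should not epimerise C6 or C8; the temporary C7 stereocentre is erased here.

Step 15
Reactants: 23 (1S,3R,4E,8E)-3-(tert-butyldimethylsilyloxy)-5,9-dimethyl-2-oxocyclodeca-4,8-dien-1-yl 2-methylpropanoate
Product: 24 (1S,3R,4E,8E)-3-hydroxy-5,9-dimethyl-2-oxocyclodeca-4,8-dien-1-yl 2-methylpropanoate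
Conditions: HF·pyridine, pyridine, THF, 0 °C → rt
Reagents that add atoms: none
Why: Buffered fluoride desilylation of an α-silyloxy ketone, chosen over basic fluoride to avoid enediol isomerisation of the allylic α-ketol, which is used at once.

Step 16
Reactants: 24 (1S,3R,4E,8E)-3-hydroxy-5,9-dimethyl-2-oxocyclodeca-4,8-dien-1-yl 2-methylpropanoate
Product: 25 (4R,5R,6R,8S)-4α,5β-epoxy-6α-hydroxy-7-oxocyclodec-1(10)E-en-8α-yl 2-methylpropanoate (germacrane numbering with methyls on C4 and C10)
Conditions: VO(acac)2 (5 mol%), t-BuOOH, CH2Cl2, 0 °C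
Reagents that add atoms: tert-butyl hydroperoxide CC(C)(C)OO
Why: Vanadium-catalysed hydroxyl-directed epoxidation touches only the allylic C4=C5 alkene; A(1,3) strain with the C15 methyl holds H-6 in the alkene plane, so oxygen is delivered to the hydroxyl-bearing face, which is also the peripheral face of the ring, setting C4 and C5 (threo to C6).

Step 17
Reactants: 26 allyl 2-(diethoxyphosphoryl)acetate
Product: 28 allyl 2-(diethoxyphosphoryl)-3-(triisopropylsilyloxy)propanoate, via sodium phosphonoacetate 27 (not isolated)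
Conditions: NaH, THF, 0 °C; i-Pr3SiOCH2Cl, 0 °C → rt
Reagents that add atoms: (chloromethoxy)triisopropylsilane ClCO[Si](C(C)C)(C(C)C)C(C)C
Why: C-alkylation of the stabilised phosphonoacetate carbanion with an α-chloro ether brings in C13 already at the protected alcohol level.

Step 18
Reactants: 28 allyl 2-(diethoxyphosphoryl)-3-(triisopropylsilyloxy)propanoate
Product: 29 2-(diethoxyphosphoryl)-3-(triisopropylsilyloxy)propanoic acid
Conditions: Pd(PPh3)4 (5 mol%), morpholine, THF, rt; aq KHSO4 work-up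
Reagents that add atoms: none
Why: Tsuji–Trost deallylation by zerovalent palladium transfers the allyl group to morpholine under neutral conditions, avoiding the hydroxide that could trigger β-elimination of the silyloxy group.

Step 19
Reactants: 25 (4R,5R,6R,8S)-4α,5β-epoxy-6α-hydroxy-7-oxocyclodec-1(10)E-en-8α-yl 2-methylpropanoate; 29 2-(diethoxyphosphoryl)-3-(triisopropylsilyloxy)propanoic acid
Product: 30 (4R,5R,6R,8S)-4α,5β-epoxy-7-oxo-8α-(2-methylpropanoyloxy)cyclodec-1(10)E-en-6α-yl 2-(diethoxyphosphoryl)-3-(triisopropylsilyloxy)propanoate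
Conditions: DCC, DMAP (cat.), CH2Cl2, 0 °C → rt
Reagents that add atoms: none
Why: Steglich esterification of the α-ketol hydroxyl attaches C11–C13 to O6 under conditions mild enough for the epoxide and the α-acyloxy ketone.

Step 20
Reactants: 30 (4R,5R,6R,8S)-4α,5β-epoxy-7-oxo-8α-(2-methylpropanoyloxy)cyclodec-1(10)E-en-6α-yl 2-(diethoxyphosphoryl)-3-(triisopropylsilyloxy)propanoate
Product: 31 (4R,5R,6S,8S)-4α,5β-epoxy-8α-(2-methylpropanoyloxy)-13-(triisopropylsilyloxy)germacra-1(10)E,7(11)-dien-12,6α-olide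
Conditions: LiCl, i-Pr2NEt, MeCN, rt
Reagents that add atoms: none
Why: Intramolecular Horner–Wadsworth–Emmons olefination under Masamune–Roush conditions closes the five-membered butenolide at the C7 ketone; the weak base is chosen to avoid β-elimination of the silyloxy group and epimerisation at C6 or C8.

Step 21
Reactants: 31 (4R,5R,6S,8S)-4α,5β-epoxy-8α-(2-methylpropanoyloxy)-13-(triisopropylsilyloxy)germacra-1(10)E,7(11)-dien-12,6α-olide
Product: 32 (4R,5R,6S,8S)-4α,5β-epoxy-13-hydroxy-8α-(2-methylpropanoyloxy)germacra-1(10)E,7(11)-dien-12,6α-olide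
Conditions: Bu4NF, AcOH, THF, 0 °C → rt
Reagents that add atoms: none
Why: Acetic acid-buffered fluoride desilylation frees the primary C13 hydroxyl without deprotonating the γ-position (C6) of the butenolide.

Step 22
Reactants: 32 (4R,5R,6S,8S)-4α,5β-epoxy-13-hydroxy-8α-(2-methylpropanoyloxy)germacra-1(10)E,7(11)-dien-12,6α-olide
Product: 33 (4R,5R,6S,8S)-13-acetoxy-4α,5β-epoxy-8α-(2-methylpropanoyloxy)germacra-1(10)E,7(11)-dien-12,6α-olide
Conditions: Ac2O, pyridine, DMAP (cat.), CH2Cl2, 0 °C
Reagents that add atoms: acetic anhydride CC(=O)OC(C)=O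
Why: Standard acetylation of the only free hydroxyl.

Step 23
Reactants: 33 (4R,5R,6S,8S)-13-acetoxy-4α,5β-epoxy-8α-(2-methylpropanoyloxy)germacra-1(10)E,7(11)-dien-12,6α-olide
Product: 34 (1R,4R,5R,6S,8S,10R)-13-acetoxy-1β,10α;4α,5β-diepoxy-8α-(2-methylpropanoyloxy)germacr-7(11)-en-12,6α-olide
Conditions: mCPBA, CH2Cl2, 0 °C
Reagents that add atoms: 3-chloroperbenzoic acid OOC(=O)c1cccc(Cl)c1
Why: Prilezhaev epoxidation reacts only at the electron-rich trisubstituted C1=C10 alkene (the butenolide alkene is electron-poor), and attack on the peripheral face of the conformer with C14 syn to C15 should give the 1β,10α epoxide, setting C1 and C10.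

**Compound list**

1 | (R)-2,2-dimethyl-1,3-dioxolane-4-carbaldehyde | O=C[C@H]1COC(C)(C)O1 | starting material
2 | propargyl bromide | C#CCBr | starting material
3 | allenylzinc bromide (propa-1,2-dienylzinc bromide, formed in situ) | C=C=C[Zn]Br | intermediate
4 | (S)-1-[(R)-2,2-dimethyl-1,3-dioxolan-4-yl]but-3-yn-1-ol | C#CC[C@H](O)[C@H]1COC(C)(C)O1 | intermediate
5 | (S)-1-[(R)-2,2-dimethyl-1,3-dioxolan-4-yl]but-3-yn-1-yl 2-methylpropanoate | C#CC[C@H](OC(=O)C(C)C)[C@H]1COC(C)(C)O1 | intermediate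
6 | (2R,3S)-1,2-dihydroxyhex-5-yn-3-yl 2-methylpropanoate | C#CC[C@H](OC(=O)C(C)C)[C@H](O)CO | intermediate
7 | (2R,3S)-1,2-bis(triethylsilyloxy)hex-5-yn-3-yl 2-methylpropanoate | C#CC[C@H](OC(=O)C(C)C)[C@H](O[Si](CC)(CC)CC)CO[Si](CC)(CC)CC | intermediate
8 | dimethyl{[(2R,3S)-3-(2-methylpropanoyloxy)-2-(triethylsilyloxy)hex-5-yn-1-yl]oxy}sulfonium chloride (formed in situ) | C#CC[C@H](OC(=O)C(C)C)[C@H](O[Si](CC)(CC)CC)CO[S+](C)C.[Cl-] | intermediate
9 | (2S,3S)-1-oxo-2-(triethylsilyloxy)hex-5-yn-3-yl 2-methylpropanoate (C6 aldehyde) | C#CC[C@H](OC(=O)C(C)C)[C@H](O[Si](CC)(CC)CC)C=O | intermediate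
10 | prop-2-yn-1-ol | C#CCO | starting material
11 | (E)-dimethyl{2-methyl-3-[(dimethylalumanyl)oxy]prop-1-en-1-yl}alumane (formed in situ) | C[Al](C)OC/C(C)=C/[Al](C)C | intermediate
12 | (E)-3-iodo-2-methylprop-2-en-1-ol | OC/C(C)=C/I | intermediate
13 | (E)-3-iodo-2-methylprop-2-enal | O=C/C(C)=C/I | intermediate
14 | (E)-1-iodo-2-methylbuta-1,3-diene | C=C/C(C)=C/I | intermediate
15 | dichloro[(1E)-2-methylbuta-1,3-dien-1-yl]chromium (trivalent chromium, formed in situ) | C=C/C(C)=C/[Cr](Cl)Cl | intermediate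
16 | (3E,5R,6R,7S)-5-hydroxy-3-methyl-6-(triethylsilyloxy)deca-1,3-dien-9-yn-7-yl 2-methylpropanoate | C=C/C(C)=C/[C@@H](O)[C@@H](O[Si](CC)(CC)CC)[C@@H](OC(=O)C(C)C)CC#C | intermediate
17 | (3E,5R,6S,7S)-5-(tert-butyldimethylsilyloxy)-3-methyl-6-(triethylsilyloxy)deca-1,3-dien-9-yn-7-yl 2-methylpropanoate | C=C/C(C)=C/[C@@H](O[Si](C)(C)C(C)(C)C)[C@@H](O[Si](CC)(CC)CC)[C@@H](OC(=O)C(C)C)CC#C | intermediate
18 | E-alkenyl(dimethyl)alane from syn-methylalumination of 17 (Al on C1, formed in situ) | C=C/C(C)=C/[C@@H](O[Si](C)(C)C(C)(C)C)[C@@H](O[Si](CC)(CC)CC)[C@@H](OC(=O)C(C)C)C/C(C)=C/[Al](C)C | intermediate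
19 | (3E,5R,6S,7S,9E)-5-(tert-butyldimethylsilyloxy)-10-iodo-3,9-dimethyl-6-(triethylsilyloxy)deca-1,3,9-trien-7-yl 2-methylpropanoate (C2=C3 vinyl terminus and C1 E-vinyl iodide) | C=C/C(C)=C/[C@@H](O[Si](C)(C)C(C)(C)C)[C@@H](O[Si](CC)(CC)CC)[C@@H](OC(=O)C(C)C)C/C(C)=C/I | intermediate
20 | 9-alkyl-9-borabicyclo[3.3.1]nonane from hydroboration of the C2=C3 vinyl group of 19 (boron on C2, formed in situ) | C(C/C(C)=C/[C@@H](O[Si](C)(C)C(C)(C)C)[C@@H](O[Si](CC)(CC)CC)[C@@H](OC(=O)C(C)C)C/C(C)=C/I)B1C2CCCC1CCC2 | intermediate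
21 | (1S,2S,3R,4E,8E)-3-(tert-butyldimethylsilyloxy)-5,9-dimethyl-2-(triethylsilyloxy)cyclodeca-4,8-dien-1-yl 2-methylpropanoate (germacrane numbering: 1(10)E,4E-diene, 6α-OTBS, 7α-OTES, 8α-isobutyrate) | C1C/C(C)=C/[C@@H](O[Si](C)(C)C(C)(C)C)[C@@H](O[Si](CC)(CC)CC)[C@@H](OC(=O)C(C)C)C/C(C)=C/1 | intermediate
22 | (1S,2S,3R,4E,8E)-3-(tert-butyldimethylsilyloxy)-2-hydroxy-5,9-dimethylcyclodeca-4,8-dien-1-yl 2-methylpropanoate (7α-OH) | C1C/C(C)=C/[C@@H](O[Si](C)(C)C(C)(C)C)[C@@H](O)[C@@H](OC(=O)C(C)C)C/C(C)=C/1 | intermediate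
23 | (1S,3R,4E,8E)-3-(tert-butyldimethylsilyloxy)-5,9-dimethyl-2-oxocyclodeca-4,8-dien-1-yl 2-methylpropanoate (C7 ketone) | C1C/C(C)=C/[C@@H](O[Si](C)(C)C(C)(C)C)C(=O)[C@@H](OC(=O)C(C)C)C/C(C)=C/1 | intermediate
24 | (1S,3R,4E,8E)-3-hydroxy-5,9-dimethyl-2-oxocyclodeca-4,8-dien-1-yl 2-methylpropanoate (6α-OH, C7 ketone) | C1C/C(C)=C/[C@@H](O)C(=O)[C@@H](OC(=O)C(C)C)C/C(C)=C/1 | intermediate
25 | (4R,5R,6R,8S)-4α,5β-epoxy-6α-hydroxy-7-oxocyclodec-1(10)E-en-8α-yl 2-methylpropanoate (germacrane numbering, methyls on C4 and C10) | C1C[C@@]2(C)O[C@@H]2[C@@H](O)C(=O)[C@@H](OC(=O)C(C)C)C/C(C)=C/1 | intermediate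
26 | allyl 2-(diethoxyphosphoryl)acetate | C=CCOC(=O)CP(=O)(OCC)OCC | starting material
27 | sodium salt of the carbanion of 26 (formed in situ) | [Na+].C=CCOC(=O)[CH-]P(=O)(OCC)OCC | intermediate
28 | allyl 2-(diethoxyphosphoryl)-3-(triisopropylsilyloxy)propanoate (racemic) | C=CCOC(=O)C(CO[Si](C(C)C)(C(C)C)C(C)C)P(=O)(OCC)OCC | intermediate
29 | 2-(diethoxyphosphoryl)-3-(triisopropylsilyloxy)propanoic acid (racemic) | OC(=O)C(CO[Si](C(C)C)(C(C)C)C(C)C)P(=O)(OCC)OCC | intermediate
30 | (4R,5R,6R,8S)-4α,5β-epoxy-7-oxo-8α-(2-methylpropanoyloxy)cyclodec-1(10)E-en-6α-yl 2-(diethoxyphosphoryl)-3-(triisopropylsilyloxy)propanoate (C11 epimers) | C1C[C@@]2(C)O[C@@H]2[C@@H](OC(=O)C(CO[Si](C(C)C)(C(C)C)C(C)C)P(=O)(OCC)OCC)C(=O)[C@@H](OC(=O)C(C)C)C/C(C)=C/1 | intermediate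
31 | (4R,5R,6S,8S)-4α,5β-epoxy-8α-(2-methylpropanoyloxy)-13-(triisopropylsilyloxy)germacra-1(10)E,7(11)-dien-12,6α-olide | CC(C)[Si](C(C)C)(C(C)C)OCC1=C2[C@@H](OC(=O)C(C)C)C/C(C)=C/CC[C@@]3(C)O[C@@H]3[C@H]2OC1=O | intermediate
32 | (4R,5R,6S,8S)-4α,5β-epoxy-13-hydroxy-8α-(2-methylpropanoyloxy)germacra-1(10)E,7(11)-dien-12,6α-olide | OCC1=C2[C@@H](OC(=O)C(C)C)C/C(C)=C/CC[C@@]3(C)O[C@@H]3[C@H]2OC1=O | intermediate
33 | (4R,5R,6S,8S)-13-acetoxy-4α,5β-epoxy-8α-(2-methylpropanoyloxy)germacra-1(10)E,7(11)-dien-12,6α-olide | CC(=O)OCC1=C2[C@@H](OC(=O)C(C)C)C/C(C)=C/CC[C@@]3(C)O[C@@H]3[C@H]2OC1=O | intermediate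
34 | (1R,4R,5R,6S,8S,10R)-13-acetoxy-1β,10α;4α,5β-diepoxy-8α-(2-methylpropanoyloxy)germacr-7(11)-en-12,6α-olide (CNP0191378.1) | CC(=O)OCC1=C2[C@@H](OC(=O)C(C)C)C[C@@]3(C)O[C@@H]3CC[C@@]3(C)O[C@@H]3[C@H]2OC1=O | target

**Count**

Total steps: 23. Longest linear sequence: 18 (steps 1–5, 9–16, 19–23); steps 6–8 and 17–18 are side branches.

**Steps most likely to fail**

Step 12. The strained ten-membered E,E-diene may close more slowly than intermolecular coupling, protodeboronation or β-hydride elimination proceed. The fallback sets out from 19 and returns at 21 through a more nucleophilic, base-free organometallic. Hydroboration with 9-BBN followed by NaBO3·4H2O oxidation would give the primary C2 alcohol F1. I2, PPh3 and imidazole would convert it into the primary C2 iodide F2. Activated Zn dust in THF–DMA at 30 °C should insert selectively into the sp3 C–I bond to give the alkylzinc iodide F3. Intramolecular Negishi coupling with Pd(PPh3)4 (zerovalent palladium) under high dilution would then form the same C1–C2 bond.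

Step 23. Facial selectivity may be poor if the macrocycle reacts through a conformer in which C14 is anti to C15. The fallback sets out from 32 and returns at 34 under reagent control. Shi epoxidation uses the D-fructose-derived ketone 1,2:4,5-di-O-isopropylidene-β-D-erythro-2,3-hexodiulo-2,6-pyranose with Oxone and K2CO3 buffer in MeCN–dimethoxymethane–H2O at 0 °C. By analogy with acyclic E-trisubstituted alkenes its spiro transition state should deliver the (1R,10R) epoxide, giving the diepoxy alcohol F4. Acetylation (Ac2O, pyridine) then gives the target and keeps the allylic acetate away from the basic oxidation medium.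

Step 9. Felkin control may erode through chelation by O7 or partial epimerisation of the α-silyloxy aldehyde, giving C6 epimers. The fallback sets out from the epimer mixture of 16 and returns at 16. Dess–Martin oxidation would give the cross-conjugated dienone F5. Corey–Bakshi–Shibata reduction with (R)-2-methyl-CBS-oxazaborolidine and catecholborane at −78 °C, with the dienyl group as the large substituent, should then give the 6R carbinol under reagent control.

**Further compounds**

F1 | step 12 | primary alcohol: 19 with the C2=C3 vinyl group converted into CH2CH2OH (hydroxyl on C2) | OCC/C(C)=C/[C@@H](O[Si](C)(C)C(C)(C)C)[C@@H](O[Si](CC)(CC)CC)[C@@H](OC(=O)C(C)C)C/C(C)=C/I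
F2 | step 12 | primary iodide: F1 with the C2 hydroxyl replaced by iodine | ICC/C(C)=C/[C@@H](O[Si](C)(C)C(C)(C)C)[C@@H](O[Si](CC)(CC)CC)[C@@H](OC(=O)C(C)C)C/C(C)=C/I
F3 | step 12 | alkylzinc iodide: zinc inserted into the C2–I bond of F2 | I[Zn]CC/C(C)=C/[C@@H](O[Si](C)(C)C(C)(C)C)[C@@H](O[Si](CC)(CC)CC)[C@@H](OC(=O)C(C)C)C/C(C)=C/I
F4 | step 23 | (1R,4R,5R,6S,8S,10R)-1β,10α;4α,5β-diepoxy-13-hydroxy-8α-(2-methylpropanoyloxy)germacr-7(11)-en-12,6α-olide | OCC1=C2[C@@H](OC(=O)C(C)C)C[C@@]3(C)O[C@@H]3CC[C@@]3(C)O[C@@H]3[C@H]2OC1=O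
F5 | step 9 | (3E,6S,7S)-3-methyl-5-oxo-6-(triethylsilyloxy)deca-1,3-dien-9-yn-7-yl 2-methylpropanoate | C=C/C(C)=C/C(=O)[C@@H](O[Si](CC)(CC)CC)[C@@H](OC(=O)C(C)C)CC#C
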